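**Retrosynthetic overview**
1. The six-membered carbocycle is left intact and bought as (S)-(+)-carvone 1, itself the product of the natural cyclase closure (C10 diphosphate → α-terpinyl cation → limonene → carvone); its C4 centre controls all new stereocentres.
2. Key disconnection: the C3–O bond and the 1,6-epoxide both come from one O2 molecule added across C3/C6 of the cross-conjugated dienol of 1 (lithium dienolate 2, silyl dienol ether 3): endoperoxide 4 → syn-bisepoxide 5 → silyl ketol 6 → epoxy ketol 7.
3. Side chain: the trisubstituted C=C is disconnected by cross-metathesis into allyl tiglate 8 and methacrylic acid 9, giving acid 10.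
4. Last disconnection: the C3 ester C–O bond, 7 + 10 through mixed anhydride 11 to the target 12.
5. Ring order: carbocycle (present in 1) → 1,2-dioxane ring of 4 → two oxiranes of 5 → the 2,3-oxirane opens and the 1,6-oxirane stays.

Assumption: the presumed biosynthesis is taken as cyclase closure to the p-menthane ring (limonene, then (S)-carvone), addition of one O2 across C3/C6 of the carvone dienol to an ascaridole-type endoperoxide that isomerises to the cis epoxy ketol, and acylation last.

**Route**

Step 1
Reactants: 1 (S)-(+)-carvone [(5S)-2-methyl-5-(prop-1-en-2-yl)cyclohex-2-en-1-one]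
Product: 3 trimethyl{[(3S)-6-methyl-3-(prop-1-en-2-yl)cyclohexa-1,5-dien-1-yl]oxy}silane (cross-conjugated Me3Si dienol ether of 1), via lithium dienolate 2 (not isolated)
Conditions: LiN(iPr)2 (commercial solution, 1.1 equiv), THF, −78 °C, 45 min; Me3SiCl (1.3 equiv), −78 → 0 °C; pentane, cold aq NaHCO3, bulb-to-bulb distillation
Reagents that add atoms: chlorotrimethylsilane, C[Si](C)(C)Cl
Why: Kinetic α′-deprotonation of the enone at C3 and O-silylation of the enolate (kinetic enolate trapping) give the 2-siloxy-1,3-diene; the C4 stereocentre is not touched.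

Step 2
Reactants: 3 trimethyl{[(3S)-6-methyl-3-(prop-1-en-2-yl)cyclohexa-1,5-dien-1-yl]oxy}silane
Product: 7 (1S,3R,4R,6S)-3-hydroxy-1-methyl-4-(prop-1-en-2-yl)-7-oxabicyclo[4.1.0]heptan-2-one (epoxy ketol; hydroxyl cis to the oxirane oxygen; both trans to isopropenyl), via endoperoxide 4 (not isolated), via siloxy bisepoxide 5 (not isolated), via silyl ether 6 (not isolated)
Conditions: O2, hν (white LED), H2TPP (5,10,15,20-tetraphenylporphyrin, 0.5 mol %), CH2Cl2, −78 °C; Ar purge; Co(TPP) (C44H28CoN4, divalent cobalt, 3 mol %), −78 → 0 °C; citric acid, MeOH, 0 °C → rt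
Reagents that add atoms: dioxygen (as singlet oxygen), O=O
Why: Proposed new method: singlet oxygen adds as a dienophile across C3/C6 of the s-cis-locked 2-siloxycyclohexa-1,3-diene (closest known type: [4+2] photooxygenation of cyclohexa-1,3-dienes to ascaridole-type endoperoxides) on the face opposite the C4 isopropenyl group, the face carbon dienophiles also take with this diene, which sets C3 and C6; Co(TPP) then cleaves the O–O bond by one-electron transfer and each oxygen radical closes onto the adjacent carbon of the C1=C2 enol ether (closest known type: Co(TPP)-catalysed endoperoxide to syn-bisepoxide isomerisation), which sets C1 on the same face; the 2-siloxy oxirane of 5 opens at C2 with a 1,4 O-to-O silyl shift as in the second stage of a Rubottom oxidation, so the C3–O bond is never broken, and acid methanolysis of the Me3Si ether frees the alcohol.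

Step 3
Reactants: 8 allyl tiglate [prop-2-en-1-yl (2E)-2-methylbut-2-enoate]; 9 methacrylic acid (2-methylprop-2-enoic acid)
Product: 10 (2E)-2-methyl-4-{[(2E)-2-methylbut-2-enoyl]oxy}but-2-enoic acid
Conditions: RuCl2(H2IMes)(=CH-C6H4-2-OiPr) (second-generation Hoveyda–Grubbs catalyst, C31H38Cl2N2ORu, 5 mol %), 9 (5 equiv), 1,4-benzoquinone (10 mol %), CH2Cl2, 40 °C, Ar sparge, 16 h
Reagents that add atoms: none
Why: Olefin cross-metathesis between the terminal allyl ester and the 1,1-disubstituted acceptor methacrylic acid (which does not homodimerise) gives the trisubstituted enoic acid with the thermodynamically preferred E geometry (CO2H trans to CH2O); the electron-poor trisubstituted tiglate C=C is inert.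

Step 4
Reactants: 7 (1S,3R,4R,6S)-3-hydroxy-1-methyl-4-(prop-1-en-2-yl)-7-oxabicyclo[4.1.0]heptan-2-one; 10 (2E)-2-methyl-4-{[(2E)-2-methylbut-2-enoyl]oxy}but-2-enoic acid
Product: 12 (1S,3R,4R,6S)-1-methyl-2-oxo-4-(prop-1-en-2-yl)-7-oxabicyclo[4.1.0]heptan-3-yl (2E)-2-methyl-4-{[(2E)-2-methylbut-2-enoyl]oxy}but-2-enoate (target CNP0251261.1), via mixed anhydride 11 (not isolated)
Conditions: 10 (1.5 equiv), 2,4,6-Cl3C6H2COCl (1.5 equiv), Et3N (3 equiv), toluene, rt, 1 h; then 7, DMAP (0.5 equiv), toluene, 0 °C → rt
Reagents that add atoms: none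
Why: Yamaguchi esterification: the aliphatic acyl group of mixed anhydride 11 is passed through the acylpyridinium ion to the equatorial C3 hydroxyl; no bond to a stereocentre is broken, so all four ring centres and both E alkenes are kept.

**Compound list**
1 | (S)-(+)-carvone, (5S)-2-methyl-5-(prop-1-en-2-yl)cyclohex-2-en-1-one | C=C(C)[C@H]1CC=C(C)C(=O)C1 | starting material
2 | lithium (3S)-6-methyl-3-(prop-1-en-2-yl)cyclohexa-1,5-dien-1-olate (kinetic dienolate of 1) | C=C(C)[C@H]1CC=C(C)C(O[Li])=C1 | intermediate
3 | trimethyl{[(3S)-6-methyl-3-(prop-1-en-2-yl)cyclohexa-1,5-dien-1-yl]oxy}silane | C=C(C)[C@H]1CC=C(C)C(O[Si](C)(C)C)=C1 | intermediate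
4 | (3R,4R,6S)-3,6-epidioxy-2-(trimethylsilyloxy)-p-mentha-1,8-diene (2,3-dioxabicyclo[2.2.2]oct-5-ene; O–O bridge on the face opposite isopropenyl) | C=C(C)[C@H]1C[C@@H]2OO[C@H]1C(O[Si](C)(C)C)=C2C | intermediate
5 | (1S,2S,3R,4R,6S)-1,6:2,3-diepoxy-2-(trimethylsilyloxy)-p-menth-8-ene (both oxirane oxygens on the face opposite isopropenyl) | C=C(C)[C@H]1C[C@@H]2O[C@]2(C)[C@]3(O[Si](C)(C)C)O[C@H]13 | intermediate
6 | (1S,3R,4R,6S)-1-methyl-4-(prop-1-en-2-yl)-3-[(trimethylsilyl)oxy]-7-oxabicyclo[4.1.0]heptan-2-one | C=C(C)[C@H]1C[C@@H]2O[C@]2(C)C(=O)[C@@H]1O[Si](C)(C)C | intermediate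
7 | (1S,3R,4R,6S)-3-hydroxy-1-methyl-4-(prop-1-en-2-yl)-7-oxabicyclo[4.1.0]heptan-2-one | C=C(C)[C@H]1C[C@@H]2O[C@]2(C)C(=O)[C@@H]1O | intermediate
8 | allyl tiglate, prop-2-en-1-yl (2E)-2-methylbut-2-enoate | C=CCOC(=O)/C(C)=C/C | starting material
9 | methacrylic acid, 2-methylprop-2-enoic acid | C=C(C)C(=O)O | starting material
10 | (2E)-2-methyl-4-{[(2E)-2-methylbut-2-enoyl]oxy}but-2-enoic acid | OC(=O)/C(C)=C/COC(=O)/C(C)=C/C | intermediate
11 | (2E)-2-methyl-4-{[(2E)-2-methylbut-2-enoyl]oxy}but-2-enoic 2,4,6-trichlorobenzoic anhydride | Clc1cc(Cl)c(C(=O)OC(=O)/C(C)=C/COC(=O)/C(C)=C/C)c(Cl)c1 | intermediate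
12 | (1S,3R,4R,6S)-1-methyl-2-oxo-4-(prop-1-en-2-yl)-7-oxabicyclo[4.1.0]heptan-3-yl (2E)-2-methyl-4-{[(2E)-2-methylbut-2-enoyl]oxy}but-2-enoate | C=C(C)[C@H]1C[C@@H]2O[C@]2(C)C(=O)[C@@H]1OC(=O)/C(C)=C/COC(=O)/C(C)=C/C | target

**Step count**
Total: 4 steps. Longest linear sequence: 3 steps (1 → 3 → 7 → 12); step 3 is a one-step branch to 10.

**Steps most likely to fail**

Step 2 is the riskiest step of the route.
- Singlet oxygen is small, so the face selectivity imposed by one allylic isopropenyl group may be only moderate; the syn isomer would have to be removed at the stage of 7.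
- A silatropic ene reaction at the silyl enol ether can compete with the cycloaddition.
- The alkoxyl radicals of the cobalt stage can fragment instead of closing.

The fallback sets out from 1 and comes back at 7. Compound 1 is epoxidised with alkaline hydrogen peroxide (30% H2O2, NaOH, MeOH, 0 °C, Weitz–Scheffer epoxidation) to the trans epoxide (1S,4S,6S)-carvone oxide F1. F1 is deprotonated at C3 with LiN(SiMe3)2 in THF at −78 °C to its lithium enolate F2. F2 is hydroxylated with 3-phenyl-2-(phenylsulfonyl)oxaziridine on the face opposite the neighbouring isopropenyl group, and an NH4Cl quench gives 7.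

Step 3 may stall for two reasons.
- Free methacrylic acid is a sluggish 1,1-disubstituted partner and can deactivate the ruthenium carbene.
- Ruthenium hydrides can isomerise the allyl ester to the prop-1-enyl ester.

The fallback sets out from 8 and comes back at 10, replacing metathesis by carbonyl olefination. The terminal alkene of 8 is cleaved selectively (OsO4 cat., NaIO4, 2,6-lutidine, dioxane/H2O; the electron-poor tiglate alkene reacts far more slowly) to 2-oxoethyl tiglate F3. A Wittig reaction of F3 with 2-(triphenylphosphoranylidene)propanal (benzene, 60 °C) gives the E enal (2E)-3-methyl-4-oxobut-2-en-1-yl tiglate F4. Pinnick oxidation of F4 (NaClO2, NaH2PO4, 2-methylbut-2-ene, tBuOH/H2O) gives 10.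

Step 4 has three foreseeable problems.
- The activated γ-acyloxy enoate can lose a γ-hydrogen under amine base (vinylketene or dienolate), which scrambles the alkene geometry or deconjugates it.
- The hindered α-ketol may acylate slowly.
- C3 may epimerise under base.

The fallback sets out from 7 and comes back at 12, finishing the side chain on the scaffold. Compound 7 is acylated with methacrylic anhydride (Et3N, DMAP cat., CH2Cl2, 0 °C), a small acyl group without γ-hydrogens, to the methacrylate F5. Cross-metathesis of F5 with 8 (3 equiv, the same ruthenium catalyst, CH2Cl2, 40 °C) gives 12. The hindered, unactivated isopropenyl group and the tiglate alkene are expected to stay out of this metathesis, though competing reaction at the isopropenyl group is the main risk of this fallback.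

**Further compounds**
F1 | step 2 | (1S,4S,6S)-1-methyl-4-(prop-1-en-2-yl)-7-oxabicyclo[4.1.0]heptan-2-one | C=C(C)[C@H]1C[C@@H]2O[C@]2(C)C(=O)C1
F2 | step 2 | lithium enolate of F1, lithium (1S,4S,6S)-1-methyl-4-(prop-1-en-2-yl)-7-oxabicyclo[4.1.0]hept-2-en-2-olate | C=C(C)[C@H]1C[C@@H]2O[C@]2(C)C(O[Li])=C1
F3 | step 3 | 2-oxoethyl (2E)-2-methylbut-2-enoate | O=CCOC(=O)/C(C)=C/C
F4 | step 3 | (2E)-3-methyl-4-oxobut-2-en-1-yl (2E)-2-methylbut-2-enoate | O=C/C(C)=C/COC(=O)/C(C)=C/C
F5 | step 4 | (1S,3R,4R,6S)-1-methyl-2-oxo-4-(prop-1-en-2-yl)-7-oxabicyclo[4.1.0]heptan-3-yl 2-methylprop-2-enoate | C=C(C)[C@H]1C[C@@H]2O[C@]2(C)C(=O)[C@@H]1OC(=O)C(C)=C
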